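**Plan**

1. Numbering: the target is numbered as an azulene (C1–C3 five-membered ring, C3a and C8a ring fusion, C4–C8 seven-membered ring). Retrosynthesis: the enol ester C–O bond, the C7 carboxyl, the C5 acetonyl group and the C4 two-carbon arm are removed first, giving a 4-methylidene-6-silyloxy hydroazulene. This is then cut at C5–C6 and C3a–C8a in one (4+3) event.
2. Enabling feature: the seven-membered ring holds the C7=C8 alkene between oxygenated C6 and C8a, which is a 1-silyloxy-1,3-diene (C6–C7–C8–C8a). The other three ring carbons C3a–C4–C5 carry one exocyclic carbon on the central C4, which is a 2-(silylmethyl)allyl cation. C8a and C3a are bridged by C1–C2–C3 of the cyclopentane, which is the three-atom tether.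
3. Forward order: catalytic asymmetric Diels–Alder, ozonolysis, Grignard addition with lactonisation, homologation to the dienol silyl ether, then the Lewis-acid (4+3) step that closes both rings at once. The δ-lactone is a temporary ring: its C–O bond is the leaving group and its carbonyl becomes the C1 carboxyl.
4. After the key step: C1 is inverted and converted to the carbinol, then C4, C5 and C7 are elaborated, and the (E)-enol ester is made last but one.
5. Stereochemistry: C1 is set by the catalytic Diels–Alder step and relays to C8a and C3a (trans fusion) in the key step; C1 is then itself corrected by kinetic protonation. C4 comes from hydroboration anti to the angular methyl, C5 from alkylation anti to the C4 substituent, and the (E)-enol ester from (E)-selective cross-metathesis followed by stereoretentive C–O coupling.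

Key step: step 7

Assumption: the (S)-configured oxazaborolidinium catalyst is taken to deliver the (1R)-adduct 3; should its facial sense be the reverse, the mirror-image catalyst is used.
Convention: β is the face of H-8a and α the face of the 3a-methyl group.

**Route**

Step 1
Reactants: 1 isoprene; 2 2,2,2-trifluoroethyl acrylate
Product: 3 2,2,2-trifluoroethyl (1R)-4-methylcyclohex-3-ene-1-carboxylate
Conditions: (S)-B-(o-tolyl)-α,α-diphenylprolinol oxazaborolidine·HNTf2 (10 mol %), isoprene (5 equiv), CH2Cl2, −20 → 0 °C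
Reagents that add atoms: none
Why: Enantioselective Diels–Alder reaction in which the cationic oxazaborolidinium binds the acrylate and shields one face, while isoprene adds with "para" regiochemistry, so the single stereocentre that is set by catalysis (the later C1) should form with high selectivity.

Step 2
Reactants: 3 2,2,2-trifluoroethyl (1R)-4-methylcyclohex-3-ene-1-carboxylate
Product: 6 2,2,2-trifluoroethyl (2R)-2-(2,2-dimethoxyethyl)-5-oxohexanoate, via secondary ozonide 4 (not isolated), via keto aldehyde 5 (not isolated)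
Conditions: O3, CH2Cl2, −78 °C; Me2S, −78 °C → rt; then HC(OMe)3, MeOH, PPTS (cat.), 0 °C
Reagents that add atoms: ozone [O-][O+]=O; trimethyl orthoformate COC(OC)OC
Why: Ozonolysis of the only alkene unmasks a methyl ketone and an aldehyde, and mild acid acetalisation should take the aldehyde alone (aldehydes react far faster than ketones), which differentiates the two carbonyl groups without touching the stereocentre.

Step 3
Reactants: 6 2,2,2-trifluoroethyl (2R)-2-(2,2-dimethoxyethyl)-5-oxohexanoate; 7 (2-bromoprop-2-en-1-yl)trimethylsilane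
Product: 10 (3R)-3-(2,2-dimethoxyethyl)-6-methyl-6-[3-(trimethylsilyl)prop-1-en-2-yl]oxan-2-one (both C6 epimers), via Grignard reagent 8 (not isolated), via magnesium alkoxide 9 (not isolated)
Conditions: 7, Mg, THF, rt; then 6, THF, −78 → 0 °C; NH4Cl (aq)
Reagents that add atoms: none
Why: Grignard addition is ketone-selective at low temperature, and on warming the tertiary alkoxide should acylate on the activated trifluoroethyl ester to close the δ-lactone; the new carbinol centre is an epimer mixture that is erased when this C–O bond ionises in step 7.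

Step 4
Reactants: 10 (3R)-3-(2,2-dimethoxyethyl)-6-methyl-6-[3-(trimethylsilyl)prop-1-en-2-yl]oxan-2-one
Product: 11 [(3R)-6-methyl-2-oxo-6-[3-(trimethylsilyl)prop-1-en-2-yl]oxan-3-yl]acetaldehyde
Conditions: PPTS, acetone/H2O, 45 °C
Reagents that add atoms: water O
Why: Mild acid hydrolysis of a dimethyl acetal, under which the allylsilane and the tertiary allylic lactone should survive.

Step 5
Reactants: 11 [(3R)-6-methyl-2-oxo-6-[3-(trimethylsilyl)prop-1-en-2-yl]oxan-3-yl]acetaldehyde; 12 (triphenylphosphoranylidene)acetaldehyde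
Product: 13 (2E)-4-[(3R)-6-methyl-2-oxo-6-[3-(trimethylsilyl)prop-1-en-2-yl]oxan-3-yl]but-2-enal
Conditions: 12 (1.1 equiv), toluene, 70 °C
Reagents that add atoms: none
Why: Wittig reaction of a stabilised ylide gives the (E)-enal by two-carbon homologation under neutral conditions that leave the lactone and its α-stereocentre alone.

Step 6
Reactants: 13 (2E)-4-[(3R)-6-methyl-2-oxo-6-[3-(trimethylsilyl)prop-1-en-2-yl]oxan-3-yl]but-2-enal
Product: 14 (3R)-6-methyl-3-[(1E,3E)-4-(triethylsilyloxy)buta-1,3-dienyl]-6-[3-(trimethylsilyl)prop-1-en-2-yl]oxan-2-one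
Conditions: TESOTf, Et3N, Et2O, −78 → 0 °C
Reagents that add atoms: triethylsilyl trifluoromethanesulfonate CC[Si](CC)(CC)OS(=O)(=O)C(F)(F)F
Why: Soft enolisation (O-silylation of the enal, then γ-deprotonation) should give the 1-silyloxy diene with the new alkene (E), while the much less acidic lactone is not enolised; any (1Z) isomer converges later because C6 becomes a ketone.

Step 7
Reactants: 14 (3R)-6-methyl-3-[(1E,3E)-4-(triethylsilyloxy)buta-1,3-dienyl]-6-[3-(trimethylsilyl)prop-1-en-2-yl]oxan-2-one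
Product: 16 (1R)-3aα-methyl-4-methylidene-6α-(triethylsilyloxy)-1,2,3,3a,4,5,6,8a-octahydroazulene-1β-carboxylic acid (8aβ-H), via trimethylsilyl ester 15 (not isolated)
Conditions: TMSOTf (20 mol %), 2,6-di-tert-butyl-4-methylpyridine (30 mol %), CH2Cl2, −78 → −40 °C; pH 7 buffer, then dilute citric acid
Reagents that add atoms: none
Why: TMSOTf silylates the lactone carbonyl and ionises the tertiary allylic C–O bond to a 2-(trimethylsilylmethyl)allyl cation tethered to the silyloxy diene; the cation terminus bonds to the diene terminus (C3a–C8a), the unsaturated silyloxocarbenium ion so formed is captured by the allylsilane terminus (C5–C6), and loss of Me3Si+ from the β-silyl cation leaves the 4-methylidene group and regenerates TMSOTf. The closest known reaction type is the intramolecular (4+3) cycloaddition of 2-(silylmethyl)allyl cations with 1,3-dienes on a three-atom tether, whose second bond formation is a Hosomi–Sakurai addition. The cyclopentane closes 5-exo-trig onto the diene terminus and the cycloheptene closes 7-endo with respect to the allylsilane (exo at the oxocarbenium carbon), the s-cis (3E)-diene delivering the cis C7=C8 bond. C8a is controlled by the C1 stereocentre, whose carboxylate arm should sit anti to the dienyl chain on the forming cyclopentane so that only one diene face is reached; C3a is controlled by the extended (exo-like) arrangement that puts the bulky silylmethylallyl arm trans to the dienyl arm and so gives the trans ring fusion; C6 follows from suprafacial addition to the (1E)-enol ether and is erased by later oxidation. The step needs (4+3) and not (3+2) closure and no protodesilylation: 1,2-attack at the oxocarbenium carbon of the cis-configured intermediate is the geometrically favoured ring closure, and the hindered pyridine scavenges triflic acid.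

Step 8
Reactants: 16 (1R)-3aα-methyl-4-methylidene-6α-(triethylsilyloxy)-1,2,3,3a,4,5,6,8a-octahydroazulene-1β-carboxylic acid
Product: 17 methyl (1R)-3aα-methyl-4-methylidene-6α-(triethylsilyloxy)-1,2,3,3a,4,5,6,8a-octahydroazulene-1β-carboxylate
Conditions: TMSCHN2, toluene/MeOH, 0 °C
Reagents that add atoms: (trimethylsilyl)diazomethane C[Si](C)(C)C=[N+]=[N-]
Why: Esterification of a carboxylic acid with a diazoalkane is neutral and should leave the allylic silyl ether and both alkenes intact.

Step 9
Reactants: 17 methyl (1R)-3aα-methyl-4-methylidene-6α-(triethylsilyloxy)-1,2,3,3a,4,5,6,8a-octahydroazulene-1β-carboxylate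
Product: 19 methyl (1S)-3aα-methyl-4-methylidene-6α-(triethylsilyloxy)-1,2,3,3a,4,5,6,8a-octahydroazulene-1α-carboxylate, via lithium enolate 18 (not isolated)
Conditions: LDA, THF, −78 → −40 °C; then 2,6-di-tert-butyl-4-methylphenol, −78 °C
Reagents that add atoms: none
Why: Kinetic protonation of the exocyclic ester enolate by a bulky proton donor should occur on the open β face (anti to the C8 ring carbon on C8a and to the angular methyl), which inverts C1 to the less stable 1α-ester that the target requires.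

Step 10
Reactants: 19 methyl (1S)-3aα-methyl-4-methylidene-6α-(triethylsilyloxy)-1,2,3,3a,4,5,6,8a-octahydroazulene-1α-carboxylate
Product: 21 2-[(1S)-3aα-methyl-4-methylidene-6α-(triethylsilyloxy)-1,2,3,3a,4,5,6,8a-octahydroazulen-1α-yl]propan-2-ol, via methyl ketone 20 (not isolated)
Conditions: MeLi (3 equiv), CeCl3, THF, −78 → 0 °C
Reagents that add atoms: methyllithium [Li]C
Why: Double addition of the weakly basic organocerium reagent to the ester gives the tertiary carbinol without enolisation, so the C1 configuration just set is kept.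

Step 11
Reactants: 21 2-[(1S)-3aα-methyl-4-methylidene-6α-(triethylsilyloxy)-1,2,3,3a,4,5,6,8a-octahydroazulen-1α-yl]propan-2-ol
Product: 24 4α-(hydroxymethyl)-1α-(2-hydroxypropan-2-yl)-3aα-methyl-1,2,3,3a,4,5,6,8a-octahydroazulen-6α-ol (4β-H), via alkylborane 22 (not isolated), via silyl ether diol 23 (not isolated)
Conditions: 9-BBN (3 equiv), THF, 60 °C; NaOH, H2O2, 0 °C → rt; then HCl (1 M), THF, rt
Reagents that add atoms: hydrogen peroxide OO
Why: Hydroboration–oxidation with 9-BBN selects the 1,1-disubstituted alkene over the ring alkene and should add from the β face, anti to the axial 3a-methyl group, placing H on C4 β and the hydroxymethyl group α; dilute acid then removes the triethylsilyl ether.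

Step 12
Reactants: 24 4α-(hydroxymethyl)-1α-(2-hydroxypropan-2-yl)-3aα-methyl-1,2,3,3a,4,5,6,8a-octahydroazulen-6α-ol
Product: 25 1α-(2-hydroxypropan-2-yl)-3aα-methyl-6-oxo-1,2,3,3a,4,5,6,8a-octahydroazulene-4α-carbaldehyde
Conditions: Dess–Martin periodinane (3 equiv), NaHCO3, CH2Cl2, 0 °C → rt
Reagents that add atoms: none
Why: Dess–Martin oxidation converts the primary alcohol to the aldehyde and the allylic C6 alcohol to the enone in one operation under buffered conditions that should not epimerise C4, and the tertiary alcohol cannot react.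

Step 13
Reactants: 25 1α-(2-hydroxypropan-2-yl)-3aα-methyl-6-oxo-1,2,3,3a,4,5,6,8a-octahydroazulene-4α-carbaldehyde
Product: 26 4α-ethenyl-1α-(2-hydroxypropan-2-yl)-3aα-methyl-2,3,3a,4,5,8a-hexahydroazulen-6(1H)-one
Conditions: CH2I2, Zn, Ti(OiPr)4, THF, rt
Reagents that add atoms: diiodomethane ICI
Why: Takai-type methylenation with the zinc–titanium gem-dimetallic reagent is non-basic and selective for aldehydes over ketones, so the enone and the C4 centre should be preserved.

Step 14
Reactants: 26 4α-ethenyl-1α-(2-hydroxypropan-2-yl)-3aα-methyl-2,3,3a,4,5,8a-hexahydroazulen-6(1H)-one; 27 3-bromoprop-1-yne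
Product: 29 4α-ethenyl-1α-(2-hydroxypropan-2-yl)-3aα-methyl-5β-(prop-2-yn-1-yl)-2,3,3a,4,5,8a-hexahydroazulen-6(1H)-one, via dilithium enolate 28 (not isolated)
Conditions: LDA (2.2 equiv), THF, −78 °C; 27, DMPU, −78 → −30 °C
Reagents that add atoms: none
Why: Kinetic deprotonation of the enone at the α' carbon C5 (the second equivalent of base is taken by the tertiary alcohol) gives the cross-conjugated enolate, whose alkylation should occur on the β face, anti to the adjacent 4α-vinyl group and the axial 3a-methyl group, which sets C5.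

Step 15
Reactants: 29 4α-ethenyl-1α-(2-hydroxypropan-2-yl)-3aα-methyl-5β-(prop-2-yn-1-yl)-2,3,3a,4,5,8a-hexahydroazulen-6(1H)-one
Product: 30 4α-ethenyl-1α-(2-hydroxypropan-2-yl)-3aα-methyl-5β-(2-oxopropyl)-2,3,3a,4,5,8a-hexahydroazulen-6(1H)-one
Conditions: (Ph3P)AuNTf2 (2 mol %), MeOH/H2O, 40 °C
Reagents that add atoms: water O
Why: Gold-catalysed Markovnikov hydration of the terminal alkyne (assisted by the neighbouring carbonyl) gives the methyl ketone of the 2-oxopropyl group, and the aqueous medium should suppress cycloisomerisation to a furan.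

Step 16
Reactants: 30 4α-ethenyl-1α-(2-hydroxypropan-2-yl)-3aα-methyl-5β-(2-oxopropyl)-2,3,3a,4,5,8a-hexahydroazulen-6(1H)-one
Product: 31 4α-ethenyl-1α-(2-hydroxypropan-2-yl)-7-iodo-3aα-methyl-5β-(2-oxopropyl)-2,3,3a,4,5,8a-hexahydroazulen-6(1H)-one
Conditions: I2, pyridine, CH2Cl2, rt
Reagents that add atoms: iodine II
Why: α-Iodination of an enone by the conjugate addition of pyridine, iodination of the enolate and elimination (a Baylis–Hillman-type sequence) is specific for the enone α-carbon C7 and should leave the saturated ketone and the vinyl group alone.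

Step 17
Reactants: 31 4α-ethenyl-1α-(2-hydroxypropan-2-yl)-7-iodo-3aα-methyl-5β-(2-oxopropyl)-2,3,3a,4,5,8a-hexahydroazulen-6(1H)-one
Product: 32 2-(trimethylsilyl)ethyl 4α-ethenyl-1α-(2-hydroxypropan-2-yl)-3aα-methyl-6-oxo-5β-(2-oxopropyl)-1,2,3,3a,4,5,6,8a-octahydroazulene-7-carboxylate
Conditions: Pd(OAc)2 (10 mol %), PPh3 (20 mol %), CO (1 atm), Me3SiCH2CH2OH (5 equiv), iPr2NEt, DMF, 50 °C
Reagents that add atoms: carbon monoxide [C-]#[O+]; 2-(trimethylsilyl)ethanol C[Si](C)(C)CCO
Why: Palladium-catalysed alkoxycarbonylation (oxidative addition of the alkenyl iodide to zerovalent palladium, CO insertion, alcoholysis) installs the C7 carboxyl as a fluoride-labile ester, and the tertiary alcohol cannot lactonise because it lies trans to the acyl group across C7=C8.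

Step 18
Reactants: 32 2-(trimethylsilyl)ethyl 4α-ethenyl-1α-(2-hydroxypropan-2-yl)-3aα-methyl-6-oxo-5β-(2-oxopropyl)-1,2,3,3a,4,5,6,8a-octahydroazulene-7-carboxylate; 33 2-ethenyl-4,4,5,5-tetramethyl-1,3,2-dioxaborolane
Product: 34 2-(trimethylsilyl)ethyl 1α-(2-hydroxypropan-2-yl)-3aα-methyl-6-oxo-5β-(2-oxopropyl)-4α-[(E)-2-(4,4,5,5-tetramethyl-1,3,2-dioxaborolan-2-yl)ethenyl]-1,2,3,3a,4,5,6,8a-octahydroazulene-7-carboxylate
Conditions: 33 (3 equiv), second-generation Grubbs catalyst (10 mol %), CH2Cl2, 40 °C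
Reagents that add atoms: none
Why: Olefin cross-metathesis of the only monosubstituted alkene with the vinylboronate should give the (E)-alkenylboronate under thermodynamic control, the electron-poor trisubstituted C7=C8 bond being inert to the catalyst.

Step 19
Reactants: 34 the (E)-alkenyl pinacol boronate
Product: 35 potassium trifluoro[(E)-2-(hydroazulen-4α-yl)ethenyl]borate corresponding to 34
Conditions: KHF2 (aq), MeOH, rt
Reagents that add atoms: potassium hydrogen difluoride [K+].[F-].F
Why: Exchange of the pinacol ester for fluoride gives the alkenyltrifluoroborate, the boron form established for copper-catalysed coupling with carboxylic acids, with the alkene geometry untouched.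

Step 20
Reactants: 35 the potassium (E)-alkenyltrifluoroborate; 36 3-methylbut-2-enoic acid
Product: 37 2-(trimethylsilyl)ethyl 1α-(2-hydroxypropan-2-yl)-3aα-methyl-4α-[(E)-2-[(3-methylbut-2-enoyl)oxy]ethenyl]-6-oxo-5β-(2-oxopropyl)-1,2,3,3a,4,5,6,8a-octahydroazulene-7-carboxylate
Conditions: 36 (3 equiv), CuBr (10 mol %), DMAP (20 mol %), 4 Å MS, O2 (1 atm), MeCN, 40 °C
Reagents that add atoms: none
Why: Copper-catalysed oxidative coupling of an alkenyltrifluoroborate with a carboxylic acid (Chan–Lam-type C–O bond formation) proceeds by transmetalation and reductive elimination with retention, so the (E)-enol ester should form, and the hindered tertiary alcohol should not compete.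

Step 21
Reactants: 37 the 2-(trimethylsilyl)ethyl ester of the target
Product: 38 (1S,3aS,4S,5S,8aS)-1-(2-hydroxypropan-2-yl)-3a-methyl-4-[(E)-2-[(3-methylbut-2-enoyl)oxy]ethenyl]-6-oxo-5-(2-oxopropyl)-1,2,3,3a,4,5,6,8a-octahydroazulene-7-carboxylic acid (CNP0290717.1)
Conditions: TASF, DMF, 0 °C; NaH2PO4 (aq)
Reagents that add atoms: none
Why: Fluoride attacks silicon and the 2-silylethyl ester fragments to ethene and the carboxylate under non-hydrolytic conditions, which should spare the enol ester, the tertiary alcohol and the enone.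

**Compound list**

1 | isoprene | C=CC(C)=C | starting material
2 | 2,2,2-trifluoroethyl acrylate | C=CC(=O)OCC(F)(F)F | starting material
3 | 2,2,2-trifluoroethyl (1R)-4-methylcyclohex-3-ene-1-carboxylate | CC1=CC[C@@H](CC1)C(=O)OCC(F)(F)F | intermediate
4 | secondary ozonide (1,2,4-trioxolane) of 3 | CC12CC[C@H](CC(O1)OO2)C(=O)OCC(F)(F)F | intermediate (not isolated)
5 | 2,2,2-trifluoroethyl (2R)-5-oxo-2-(2-oxoethyl)hexanoate | O=CC[C@@H](CCC(C)=O)C(=O)OCC(F)(F)F | intermediate (not isolated)
6 | 2,2,2-trifluoroethyl (2R)-2-(2,2-dimethoxyethyl)-5-oxohexanoate | COC(OC)C[C@@H](CCC(C)=O)C(=O)OCC(F)(F)F | intermediate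
7 | (2-bromoprop-2-en-1-yl)trimethylsilane | C=C(Br)C[Si](C)(C)C | starting material
8 | [3-(trimethylsilyl)prop-1-en-2-yl]magnesium bromide | C=C([Mg]Br)C[Si](C)(C)C | intermediate (not isolated)
9 | bromomagnesium tertiary alkoxide from addition of 8 to the ketone of 6 | COC(OC)C[C@@H](CCC(C)(O[Mg]Br)C(=C)C[Si](C)(C)C)C(=O)OCC(F)(F)F | intermediate (not isolated)
10 | (3R)-3-(2,2-dimethoxyethyl)-6-methyl-6-[3-(trimethylsilyl)prop-1-en-2-yl]oxan-2-one (both C6 epimers) | COC(OC)C[C@H]1CCC(C)(C(=C)C[Si](C)(C)C)OC1=O | intermediate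
11 | [(3R)-6-methyl-2-oxo-6-[3-(trimethylsilyl)prop-1-en-2-yl]oxan-3-yl]acetaldehyde | O=CC[C@H]1CCC(C)(C(=C)C[Si](C)(C)C)OC1=O | intermediate
12 | (triphenylphosphoranylidene)acetaldehyde | O=CC=P(c1ccccc1)(c1ccccc1)c1ccccc1 | starting material
13 | (2E)-4-[(3R)-6-methyl-2-oxo-6-[3-(trimethylsilyl)prop-1-en-2-yl]oxan-3-yl]but-2-enal | O=C/C=C/C[C@H]1CCC(C)(C(=C)C[Si](C)(C)C)OC1=O | intermediate
14 | (3R)-6-methyl-3-[(1E,3E)-4-(triethylsilyloxy)buta-1,3-dienyl]-6-[3-(trimethylsilyl)prop-1-en-2-yl]oxan-2-one | CC[Si](CC)(CC)O/C=C/C=C/[C@H]1CCC(C)(C(=C)C[Si](C)(C)C)OC1=O | intermediate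
15 | trimethylsilyl ester of 16 | C1[C@@H](O[Si](CC)(CC)CC)C=C[C@H]2[C@H](C(=O)O[Si](C)(C)C)CC[C@]2(C)C1=C | intermediate (not isolated)
16 | (1R)-3aα-methyl-4-methylidene-6α-(triethylsilyloxy)-1,2,3,3a,4,5,6,8a-octahydroazulene-1β-carboxylic acid (8aβ-H, trans-fused) | C1[C@@H](O[Si](CC)(CC)CC)C=C[C@H]2[C@H](C(=O)O)CC[C@]2(C)C1=C | intermediate
17 | methyl ester of 16 (1β-CO2Me) | C1[C@@H](O[Si](CC)(CC)CC)C=C[C@H]2[C@H](C(=O)OC)CC[C@]2(C)C1=C | intermediate
18 | lithium enolate of 17 (ketene acetal at C1) | C1[C@@H](O[Si](CC)(CC)CC)C=C[C@H]2C(=C(O[Li])OC)CC[C@]2(C)C1=C | intermediate (not isolated)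
19 | methyl (1S)-3aα-methyl-4-methylidene-6α-(triethylsilyloxy)-1,2,3,3a,4,5,6,8a-octahydroazulene-1α-carboxylate (C1 epimer of 17) | C1[C@@H](O[Si](CC)(CC)CC)C=C[C@H]2[C@@H](C(=O)OC)CC[C@]2(C)C1=C | intermediate
20 | 1α-acetyl analogue of 19 (methyl ketone) | C1[C@@H](O[Si](CC)(CC)CC)C=C[C@H]2[C@@H](C(C)=O)CC[C@]2(C)C1=C | intermediate (not isolated)
21 | 2-[(1S)-3aα-methyl-4-methylidene-6α-(triethylsilyloxy)-1,2,3,3a,4,5,6,8a-octahydroazulen-1α-yl]propan-2-ol | C1[C@@H](O[Si](CC)(CC)CC)C=C[C@H]2[C@@H](C(C)(C)O)CC[C@]2(C)C1=C | intermediate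
22 | B-alkyl-9-borabicyclo[3.3.1]nonane from 21 (boron on the exocyclic carbon, 4β-H) | C1[C@@H](O[Si](CC)(CC)CC)C=C[C@H]2[C@@H](C(C)(C)O)CC[C@]2(C)[C@H]1CB1C2CCCC1CCC2 | intermediate (not isolated)
23 | 4α-(hydroxymethyl) derivative of 21 (4β-H, 6-O-triethylsilyl) | C1[C@@H](O[Si](CC)(CC)CC)C=C[C@H]2[C@@H](C(C)(C)O)CC[C@]2(C)[C@H]1CO | intermediate (not isolated)
24 | 4α-(hydroxymethyl)-1α-(2-hydroxypropan-2-yl)-3aα-methyl-1,2,3,3a,4,5,6,8a-octahydroazulen-6α-ol | C1[C@@H](O)C=C[C@H]2[C@@H](C(C)(C)O)CC[C@]2(C)[C@H]1CO | intermediate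
25 | 1α-(2-hydroxypropan-2-yl)-3aα-methyl-6-oxo-1,2,3,3a,4,5,6,8a-octahydroazulene-4α-carbaldehyde | C1C(=O)C=C[C@H]2[C@@H](C(C)(C)O)CC[C@]2(C)[C@H]1C=O | intermediate
26 | 4α-ethenyl-1α-(2-hydroxypropan-2-yl)-3aα-methyl-2,3,3a,4,5,8a-hexahydroazulen-6(1H)-one | C1C(=O)C=C[C@H]2[C@@H](C(C)(C)O)CC[C@]2(C)[C@H]1C=C | intermediate
27 | 3-bromoprop-1-yne | C#CCBr | starting material
28 | dilithium salt of 26 (C5=C6 enolate and tertiary alkoxide) | C1=C(O[Li])C=C[C@H]2[C@@H](C(C)(C)O[Li])CC[C@]2(C)[C@H]1C=C | intermediate (not isolated)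
29 | 5β-(prop-2-yn-1-yl) derivative of 26 | C#CC[C@@H]1C(=O)C=C[C@H]2[C@@H](C(C)(C)O)CC[C@]2(C)[C@H]1C=C | intermediate
30 | 4α-ethenyl-1α-(2-hydroxypropan-2-yl)-3aα-methyl-5β-(2-oxopropyl)-2,3,3a,4,5,8a-hexahydroazulen-6(1H)-one | CC(=O)C[C@@H]1C(=O)C=C[C@H]2[C@@H](C(C)(C)O)CC[C@]2(C)[C@H]1C=C | intermediate
31 | 7-iodo derivative of 30 | CC(=O)C[C@@H]1C(=O)C(I)=C[C@H]2[C@@H](C(C)(C)O)CC[C@]2(C)[C@H]1C=C | intermediate
32 | 2-(trimethylsilyl)ethyl 4α-ethenyl-1α-(2-hydroxypropan-2-yl)-3aα-methyl-6-oxo-5β-(2-oxopropyl)-1,2,3,3a,4,5,6,8a-octahydroazulene-7-carboxylate | CC(=O)C[C@@H]1C(=O)C(C(=O)OCC[Si](C)(C)C)=C[C@H]2[C@@H](C(C)(C)O)CC[C@]2(C)[C@H]1C=C | intermediate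
33 | 2-ethenyl-4,4,5,5-tetramethyl-1,3,2-dioxaborolane | C=CB1OC(C)(C)C(C)(C)O1 | starting material
34 | 4α-[(E)-2-(4,4,5,5-tetramethyl-1,3,2-dioxaborolan-2-yl)ethenyl] analogue of 32 | CC(=O)C[C@@H]1C(=O)C(C(=O)OCC[Si](C)(C)C)=C[C@H]2[C@@H](C(C)(C)O)CC[C@]2(C)[C@H]1/C=C/B1OC(C)(C)C(C)(C)O1 | intermediate
35 | potassium (E)-alkenyltrifluoroborate corresponding to 34 | CC(=O)C[C@@H]1C(=O)C(C(=O)OCC[Si](C)(C)C)=C[C@H]2[C@@H](C(C)(C)O)CC[C@]2(C)[C@H]1/C=C/[B-](F)(F)F.[K+] | intermediate
36 | 3-methylbut-2-enoic acid | CC(C)=CC(=O)O | starting material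
37 | 2-(trimethylsilyl)ethyl ester of the target | CC(=O)C[C@@H]1C(=O)C(C(=O)OCC[Si](C)(C)C)=C[C@H]2[C@@H](C(C)(C)O)CC[C@]2(C)[C@H]1/C=C/OC(=O)C=C(C)C | intermediate
38 | (1S,3aS,4S,5S,8aS)-1-(2-hydroxypropan-2-yl)-3a-methyl-4-[(E)-2-[(3-methylbut-2-enoyl)oxy]ethenyl]-6-oxo-5-(2-oxopropyl)-1,2,3,3a,4,5,6,8a-octahydroazulene-7-carboxylic acid | CC(=O)C[C@@H]1C(=O)C(C(=O)O)=C[C@H]2[C@@H](C(C)(C)O)CC[C@]2(C)[C@H]1/C=C/OC(=O)C=C(C)C | target

**Totals and risks**

Total step count: 21. Longest linear sequence: 21 steps (from 1 and 2; all other partners are commercial).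

The three steps most likely to fail:

Step 7. What may go wrong: protodesilylation of the allylsilane before the second bond forms, closure by 1,4-attack to a five-membered (3+2) product, or erosion of the ring-fusion selectivity. Fallback through a more stabilised 2-silyloxyallyl cation, setting out from 6: addition of 1-ethoxyvinyllithium (ethyl vinyl ether, t-BuLi, THF, −78 °C) with lactonisation on warming should give (3R)-3-(2,2-dimethoxyethyl)-6-(1-ethoxyethenyl)-6-methyloxan-2-one F1. Dilute HCl in THF hydrolyses the enol ether and the acetal to [(3R)-6-acetyl-6-methyl-2-oxooxan-3-yl]acetaldehyde F2. Aldehyde-selective Wittig reaction with 12 gives (2E)-4-[(3R)-6-acetyl-6-methyl-2-oxooxan-3-yl]but-2-enal F3. TESOTf (2.2 equiv) and Et3N silylate both enolisable carbonyls to the bis(silyl enol ether) (3R)-6-methyl-3-[(1E,3E)-4-(triethylsilyloxy)buta-1,3-dienyl]-6-[1-(triethylsilyloxy)ethenyl]oxan-2-one F4. TMSOTf then ionises the lactone to a 2-(triethylsilyloxy)allyl cation, whose (4+3) cycloaddition, a long-established reaction class, gives after work-up (1R)-3aα-methyl-4-oxo-6α-(triethylsilyloxy)-1,2,3,3a,4,5,6,8a-octahydroazulene-1β-carboxylic acid F5. TMSCHN2 gives its methyl ester F6, and Wittig methylenation of the C4 ketone (Ph3P=CH2, toluene, 80 °C) comes back to the route at 17.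

Step 9. What may go wrong: slow deprotonation of the hindered 1α-hydrogen, or protonation of the enolate with poor facial selectivity, so that the 1β-ester persists. Fallback through a ketene, setting out from 16: Ghosez's reagent (CH2Cl2, 0 °C) gives the acid chloride of 16 F7. Et3N (toluene, 60 °C) eliminates HCl to the ketene at C1 F8. Addition of MeOH at −78 °C protonates the resulting enol at C1 from the open β face, the known stereochemical course of alcohol additions to ketenes. This comes back to the route at 19.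

Step 18. What may go wrong: sluggish cross-metathesis at the vinyl group, which is flanked by a quaternary and a tertiary carbon, with catalyst decay or self-metathesis of 33 taking over. Fallback by cleavage and olefination, setting out from 32: Lemieux–Johnson cleavage (OsO4 cat., NaIO4, 2,6-lutidine, dioxane/H2O) of the only electron-rich alkene gives the 4α-formyl analogue of 32 F9. Takai–Utimoto boron olefination (CrCl2, Cl2CHB(pin), LiI, THF) then gives the (E)-alkenylboronate and comes back to the route at 34.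

Further compounds
F1 | step 7 | (3R)-3-(2,2-dimethoxyethyl)-6-(1-ethoxyethenyl)-6-methyloxan-2-one | COC(OC)C[C@H]1CCC(C)(C(=C)OCC)OC1=O
F2 | step 7 | [(3R)-6-acetyl-6-methyl-2-oxooxan-3-yl]acetaldehyde | O=CC[C@H]1CCC(C)(C(C)=O)OC1=O
F3 | step 7 | (2E)-4-[(3R)-6-acetyl-6-methyl-2-oxooxan-3-yl]but-2-enal | O=C/C=C/C[C@H]1CCC(C)(C(C)=O)OC1=O
F4 | step 7 | (3R)-6-methyl-3-[(1E,3E)-4-(triethylsilyloxy)buta-1,3-dienyl]-6-[1-(triethylsilyloxy)ethenyl]oxan-2-one | CC[Si](CC)(CC)O/C=C/C=C/[C@H]1CCC(C)(C(=C)O[Si](CC)(CC)CC)OC1=O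
F5 | step 7 | (1R)-3aα-methyl-4-oxo-6α-(triethylsilyloxy)-1,2,3,3a,4,5,6,8a-octahydroazulene-1β-carboxylic acid | C1[C@@H](O[Si](CC)(CC)CC)C=C[C@H]2[C@H](C(=O)O)CC[C@]2(C)C1=O
F6 | step 7 | methyl ester of F5 | C1[C@@H](O[Si](CC)(CC)CC)C=C[C@H]2[C@H](C(=O)OC)CC[C@]2(C)C1=O
F7 | step 9 | acid chloride of 16 | C1[C@@H](O[Si](CC)(CC)CC)C=C[C@H]2[C@H](C(=O)Cl)CC[C@]2(C)C1=C
F8 | step 9 | ketene at C1 derived from F7 | C1[C@@H](O[Si](CC)(CC)CC)C=C[C@H]2C(=C=O)CC[C@]2(C)C1=C
F9 | step 18 | 4α-formyl analogue of 32 | CC(=O)C[C@@H]1C(=O)C(C(=O)OCC[Si](C)(C)C)=C[C@H]2[C@@H](C(C)(C)O)CC[C@]2(C)[C@H]1C=O
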